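**Plan**

1. Retrosynthesis: first remove a tert-butyl helper from the quinone hydroxyl. Then cut the quinone ring bond between the ring CH and the carbonyl carbon that lies next to C–OH, going back through a dienylketene to a cyclobut-2-enone.
2. Next cut the bond from that four-membered ring to the allylic CH2 of the side chain (allylbarium plus a squarate-derived ketone). Cut the side chain at CH2OH (formaldehyde), at the vinylic methyl (carboalumination) and at the alkyne–CH2 bond, and cut the ring–CH2 bond by a Claisen rearrangement.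
3. Forward: the cyclohexene with its stereocentre comes first, then the E-configured chain, then the union with the squarate unit. The six-membered quinone ring arises last, followed by unmasking of the hydroxyl.
4. Enabling feature: a strained four-membered ring made of C1 (carbonyl), C2 (O-tert-butyl), C3 (side chain) and sp3 C4 (OMe and 1-methoxyvinyl). Thermal cleavage of the C1–C4 bond releases the strain and gives a ketene whose carbon C1 and the vinyl CH2 are the termini of a hexatriene.
5. Stereochemistry: the single stereocentre is set by a catalyst-controlled ketone reduction and relayed suprafacially by a Johnson–Claisen rearrangement. The E alkene comes from syn-carboalumination of a terminal alkyne.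

Key step: step 10

Assumption: di-tert-butyl squarate (15) is taken as a purchasable squaric ester. Compounds 17, 18 and 20–22 are racemic at the sp3 carbon of the four-membered ring (epimer mixtures once the side chain is attached); this is of no consequence because that carbon becomes a quinone carbonyl carbon in step 10.

Abbreviation: R = (2E)-3-methyl-5-[(1S)-2,6,6-trimethylcyclohex-2-en-1-yl]pent-2-en-1-yl.

**Route**

Step 1
Reactants: 1 2,4,4-trimethylcyclohex-2-en-1-one
Product: 2 (1R)-2,4,4-trimethylcyclohex-2-en-1-ol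
Conditions: (3aS)-1-methyl-3,3-diphenyltetrahydro-1H,3H-pyrrolo[1,2-c][1,3,2]oxazaborole (10 mol %), BH3·SMe2 (0.6 equiv), THF, −20 °C; MeOH, then aq. work-up
Reagents that add atoms: none
Why: CBS reduction; the catalyst-bound borane should deliver hydride to the carbonyl face that keeps the larger, substituted-alkene arm away from the B-methyl group (as with aryl methyl ketones), which sets the (R)-carbinol centre by 1,2-reduction only.

Step 2
Reactants: 2 (1R)-2,4,4-trimethylcyclohex-2-en-1-ol
Product: 5 ethyl 2-[(1S)-2,6,6-trimethylcyclohex-2-en-1-yl]acetate, via mixed orthoester 3 (not isolated), via ketene acetal 4 (not isolated)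
Conditions: MeC(OEt)3 (6 equiv), cat. EtCO2H, 140 °C, EtOH distilled off
Reagents that add atoms: triethyl orthoacetate, CC(OCC)(OCC)OCC
Why: Johnson–Claisen rearrangement; the [3,3] shift is suprafacial, so the new C–C bond forms on the ring face that carried the C–O bond and the (R)-carbinol centre is relayed into the (S)-configured ring carbon next to the gem-dimethyl group, with the alkene moving to the trisubstituted position of the target.

Step 3
Reactants: 5 ethyl 2-[(1S)-2,6,6-trimethylcyclohex-2-en-1-yl]acetate
Product: 6 2-[(1S)-2,6,6-trimethylcyclohex-2-en-1-yl]ethan-1-ol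
Conditions: LiAlH4, Et2O, 0 °C; aq. NaOH work-up
Reagents that add atoms: none
Why: Standard hydride reduction of an ester to the primary alcohol; the allylic ring C–H is not acidic under these conditions, so the stereocentre is untouched.

Step 4
Reactants: 6 2-[(1S)-2,6,6-trimethylcyclohex-2-en-1-yl]ethan-1-ol
Product: 7 (6S)-6-(2-iodoethyl)-1,5,5-trimethylcyclohex-1-ene
Conditions: I2, PPh3, imidazole, CH2Cl2, 0 °C to rt
Reagents that add atoms: iodine, [I][I]
Why: Appel-type iodination of a primary alcohol (alkoxyphosphonium activation, SN2 by iodide) under buffered conditions that do not touch the trisubstituted alkene.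

Step 5
Reactants: 7 (6S)-6-(2-iodoethyl)-1,5,5-trimethylcyclohex-1-ene
Product: 8 (6S)-6-(but-3-yn-1-yl)-1,5,5-trimethylcyclohex-1-ene
Conditions: LiC≡CH·H2NCH2CH2NH2, DMSO, rt
Reagents that add atoms: lithium acetylide ethylenediamine complex, [Li]C#C.NCCN
Why: SN2 alkylation of acetylide by an unhindered primary iodide in a dipolar aprotic solvent gives the terminal alkyne needed for carbometalation.

Step 6
Reactants: 8 (6S)-6-(but-3-yn-1-yl)-1,5,5-trimethylcyclohex-1-ene
Product: 11 (2E)-3-methyl-5-[(1S)-2,6,6-trimethylcyclohex-2-en-1-yl]pent-2-en-1-ol (R–OH), via alkenylalane 9 (not isolated), via lithium alkenylaluminate 10 (not isolated)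
Conditions: AlMe3 (2 equiv), Cp2ZrCl2 (0.25 equiv), CH2Cl2, rt; volatiles removed; n-BuLi, THF–hexane, −78 to 0 °C; (CH2O)n, rt; aq. KNaC4H4O6 (potassium sodium tartrate)
Reagents that add atoms: trimethylaluminium, C[Al](C)C; paraformaldehyde (as formaldehyde), C=O
Why: Zirconium-catalysed methylalumination (Negishi carboalumination) adds methyl and aluminium syn across the terminal alkyne with aluminium at the terminus, and hydroxymethylation of the derived aluminate retains the geometry, which gives the E trisubstituted alkene.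

Step 7
Reactants: 11 (2E)-3-methyl-5-[(1S)-2,6,6-trimethylcyclohex-2-en-1-yl]pent-2-en-1-ol
Product: 13 (6S)-6-[(3E)-5-chloro-3-methylpent-3-en-1-yl]-1,5,5-trimethylcyclohex-1-ene (R–Cl), via allylic mesylate 12 (not isolated)
Conditions: MsCl, LiCl, 2,4,6-collidine, DMF, 0 °C
Reagents that add atoms: lithium chloride, [Li+].[Cl-]
Why: Mesylation and chloride displacement at the primary carbon under buffered conditions convert primary allylic alcohols into primary allylic chlorides without allylic transposition or loss of alkene geometry.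

Step 8
Reactants: 14 methyl vinyl ether; 15 di-tert-butyl squarate (3,4-di-tert-butoxycyclobut-3-ene-1,2-dione)
Product: 18 2,3-di-tert-butoxy-4-methoxy-4-(1-methoxyethenyl)cyclobut-2-en-1-one (racemic), via 1-methoxyvinyllithium 16 (not isolated), via lithium alkoxide 17 (not isolated)
Conditions: 14 (excess), t-BuLi, THF, −78 to 0 °C; added to 15, THF, −78 °C; MeOSO2CF3, −78 to −20 °C
Reagents that add atoms: methyl trifluoromethanesulfonate, COS(=O)(=O)C(F)(F)F
Why: The α-alkoxyvinyl lithium from deprotonation of methyl vinyl ether adds 1,2 to one of the two equivalent squarate carbonyls, and O-methylation of the tertiary alkoxide installs the donor needed in step 10 and blocks alkoxide-driven ring opening.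

Step 9
Reactants: 13 (6S)-6-[(3E)-5-chloro-3-methylpent-3-en-1-yl]-1,5,5-trimethylcyclohex-1-ene; 18 2,3-di-tert-butoxy-4-methoxy-4-(1-methoxyethenyl)cyclobut-2-en-1-one
Product: 22 2-tert-butoxy-4-methoxy-4-(1-methoxyethenyl)-3-R-cyclobut-2-en-1-one (both C4 epimers), via allylbarium chloride 19 (not isolated), via barium alkoxide 20 (not isolated), via trifluoroacetate 21 (not isolated)
Conditions: BaI2 (1.0 equiv), Li(C12H10) (lithium biphenylide, 2.0 equiv), THF, rt then −78 °C; 13 (1.0 equiv), −78 °C; 18 (0.9 equiv), −78 °C; pyridine, (CF3CO)2O, −78 °C; aq. NaHCO3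
Reagents that add atoms: none
Why: Allylbarium reagents made from allylic chlorides and active barium at −78 °C add to ketones through the unsubstituted terminus with retention of E geometry, and acylation of the tertiary alkoxide triggers the squarate-type ionisation (alkoxy-stabilised cyclobutenyl cation, loss of isobutene) that places the new carbonyl and the side-chain carbon on either side of the quaternary carbon.

Step 10
Reactants: 22 2-tert-butoxy-4-methoxy-4-(1-methoxyethenyl)-3-R-cyclobut-2-en-1-one
Product: 26 2-tert-butoxy-5-methoxy-3-R-cyclohexa-2,5-diene-1,4-dione, via dienylketene 23 (not isolated), via cyclohexadienone 24 (not isolated), via phenol 25 (not isolated)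
Conditions: degassed PhMe, 110 °C; concentrate; PhI(OAc)2, MeCN–H2O, 0 °C
Reagents that add atoms: water, O
Why: Heating opens the strained four-membered ring by conrotatory 4π-electrocyclic cleavage of the bond between the carbonyl carbon and the quaternary carbon, giving dienylketene 23, and the release of ring strain drives the opening forward. The opening is torquoselective: the methoxy donor on the quaternary carbon rotates outward, so the 1-methoxyvinyl group turns inward and ends cis to the ketene, which is the geometry the closure needs. Thermal disrotatory 6π-electrocyclisation then joins the ketene carbon to the terminal CH2 of the methoxyvinyl group, closing the six-membered carbocycle as dienone 24, which tautomerises to phenol 25; this is the Moore-type ring expansion of 4-alkenyl-4-alkoxycyclobutenones. No stereocentre is created, the sp3 ring carbon is destroyed, and the side-chain stereocentre is remote and untouched. The regiochemistry follows from the order of the two carbonyl additions in steps 8 and 9, which places the new carbonyl carbon between the ring CH and the carbon bearing O-tert-butyl and the side chain next to that carbon. PhI(OAc)2 in wet acetonitrile then oxidises the phenol at the position para to the hydroxyl, where water displaces the helper methoxy group as methanol and the para-quinone results.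

Step 11
Reactants: 26 2-tert-butoxy-5-methoxy-3-R-cyclohexa-2,5-diene-1,4-dione
Product: 27 2-hydroxy-5-methoxy-3-{(2E)-3-methyl-5-[(1S)-2,6,6-trimethylcyclohex-2-en-1-yl]pent-2-en-1-yl}cyclohexa-2,5-diene-1,4-dione
Conditions: CF3CO2H (10 equiv), CH2Cl2, 0 °C, short reaction time
Reagents that add atoms: none
Why: The tert-butyl vinylogous ester behaves like a tert-butyl ester and should lose isobutene by acidolysis (E1) to free the acidic quinone hydroxyl, while the methyl vinylogous ester cannot ionise and stays.

**Compound list**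

1 | 2,4,4-trimethylcyclohex-2-en-1-one | CC1=CC(C)(C)CCC1=O | starting material
2 | (1R)-2,4,4-trimethylcyclohex-2-en-1-ol | CC1=CC(C)(C)CC[C@H]1O | intermediate
3 | (6R)-6-(1,1-diethoxyethoxy)-1,3,3-trimethylcyclohex-1-ene (mixed orthoester) | CC1=CC(C)(C)CC[C@H]1OC(C)(OCC)OCC | intermediate
4 | (6R)-6-[(1-ethoxyethenyl)oxy]-1,3,3-trimethylcyclohex-1-ene (ketene acetal) | CC1=CC(C)(C)CC[C@H]1OC(=C)OCC | intermediate
5 | ethyl 2-[(1S)-2,6,6-trimethylcyclohex-2-en-1-yl]acetate | CCOC(=O)C[C@@H]1C(C)=CCCC1(C)C | intermediate
6 | 2-[(1S)-2,6,6-trimethylcyclohex-2-en-1-yl]ethan-1-ol | OCC[C@@H]1C(C)=CCCC1(C)C | intermediate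
7 | (6S)-6-(2-iodoethyl)-1,5,5-trimethylcyclohex-1-ene | ICC[C@@H]1C(C)=CCCC1(C)C | intermediate
8 | (6S)-6-(but-3-yn-1-yl)-1,5,5-trimethylcyclohex-1-ene | C#CCC[C@@H]1C(C)=CCCC1(C)C | intermediate
9 | dimethyl{(1E)-2-methyl-4-[(1S)-2,6,6-trimethylcyclohex-2-en-1-yl]but-1-en-1-yl}alane | C[Al](C)/C=C(\C)CC[C@@H]1C(C)=CCCC1(C)C | intermediate
10 | lithium butyl(dimethyl){(1E)-2-methyl-4-[(1S)-2,6,6-trimethylcyclohex-2-en-1-yl]but-1-en-1-yl}aluminate | [Li+].CCCC[Al-](C)(C)/C=C(\C)CC[C@@H]1C(C)=CCCC1(C)C | intermediate
11 | (2E)-3-methyl-5-[(1S)-2,6,6-trimethylcyclohex-2-en-1-yl]pent-2-en-1-ol | OC/C=C(\C)CC[C@@H]1C(C)=CCCC1(C)C | intermediate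
12 | (2E)-3-methyl-5-[(1S)-2,6,6-trimethylcyclohex-2-en-1-yl]pent-2-en-1-yl methanesulfonate | CS(=O)(=O)OC/C=C(\C)CC[C@@H]1C(C)=CCCC1(C)C | intermediate
13 | (6S)-6-[(3E)-5-chloro-3-methylpent-3-en-1-yl]-1,5,5-trimethylcyclohex-1-ene | ClC/C=C(\C)CC[C@@H]1C(C)=CCCC1(C)C | intermediate
14 | methyl vinyl ether | COC=C | starting material
15 | di-tert-butyl squarate (3,4-di-tert-butoxycyclobut-3-ene-1,2-dione) | CC(C)(C)OC1=C(OC(C)(C)C)C(=O)C1=O | starting material
16 | 1-methoxyvinyllithium | [Li]C(=C)OC | intermediate
17 | lithium 2,3-di-tert-butoxy-1-(1-methoxyethenyl)-4-oxocyclobut-2-en-1-olate (racemic) | [Li+].[O-]C1(C(=C)OC)C(OC(C)(C)C)=C(OC(C)(C)C)C1=O | intermediate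
18 | 2,3-di-tert-butoxy-4-methoxy-4-(1-methoxyethenyl)cyclobut-2-en-1-one (racemic) | COC(=C)C1(OC)C(OC(C)(C)C)=C(OC(C)(C)C)C1=O | intermediate
19 | chloro{(2E)-3-methyl-5-[(1S)-2,6,6-trimethylcyclohex-2-en-1-yl]pent-2-en-1-yl}barium | Cl[Ba]C/C=C(\C)CC[C@@H]1C(C)=CCCC1(C)C | intermediate
20 | chlorobarium 2,3-di-tert-butoxy-4-methoxy-4-(1-methoxyethenyl)-1-R-cyclobut-2-en-1-olate (epimer mixture) | COC(=C)C1(OC)C(OC(C)(C)C)=C(OC(C)(C)C)C1(O[Ba]Cl)C/C=C(\C)CC[C@@H]2C(C)=CCCC2(C)C | intermediate
21 | 2,3-di-tert-butoxy-4-methoxy-4-(1-methoxyethenyl)-1-R-cyclobut-2-en-1-yl trifluoroacetate (epimer mixture) | COC(=C)C1(OC)C(OC(C)(C)C)=C(OC(C)(C)C)C1(OC(=O)C(F)(F)F)C/C=C(\C)CC[C@@H]2C(C)=CCCC2(C)C | intermediate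
22 | 2-tert-butoxy-4-methoxy-4-(1-methoxyethenyl)-3-R-cyclobut-2-en-1-one (epimer mixture) | COC(=C)C1(OC)C(C/C=C(\C)CC[C@@H]2C(C)=CCCC2(C)C)=C(OC(C)(C)C)C1=O | intermediate
23 | dienylketene: 2-tert-butoxy-4,5-dimethoxy-3-R-hexa-1,3,5-trien-1-one, methoxyvinyl group cis to the ketene-bearing carbon | O=C=C(OC(C)(C)C)/C(C/C=C(\C)CC[C@@H]1C(C)=CCCC1(C)C)=C(/OC)C(=C)OC | intermediate
24 | 2-tert-butoxy-4,5-dimethoxy-3-R-cyclohexa-2,4-dien-1-one | O=C1CC(OC)=C(OC)C(C/C=C(\C)CC[C@@H]2C(C)=CCCC2(C)C)=C1OC(C)(C)C | intermediate
25 | 2-tert-butoxy-4,5-dimethoxy-3-R-phenol | COc1cc(O)c(OC(C)(C)C)c(C/C=C(\C)CC[C@@H]2C(C)=CCCC2(C)C)c1OC | intermediate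
26 | 2-tert-butoxy-5-methoxy-3-R-cyclohexa-2,5-diene-1,4-dione | COC1=CC(=O)C(OC(C)(C)C)=C(C/C=C(\C)CC[C@@H]2C(C)=CCCC2(C)C)C1=O | intermediate
27 | 2-hydroxy-5-methoxy-3-{(2E)-3-methyl-5-[(1S)-2,6,6-trimethylcyclohex-2-en-1-yl]pent-2-en-1-yl}cyclohexa-2,5-diene-1,4-dione | COC1=CC(=O)C(O)=C(C/C=C(\C)CC[C@@H]2C(C)=CCCC2(C)C)C1=O | target

**Step count and risks**

Total step count: 11. Longest linear sequence: 10 steps (steps 1–7, then 9, 10 and 11); step 8 is a one-step side branch.

Steps most likely to fail:

Step 9. The allyl metal may react through its substituted terminus or lose its E geometry, addition at the hindered vinylogous-ester carbonyl may be slow, and the enol ether may be hydrolysed during the acylation. Fallback: set out from 18 and form the same bond with the side chain as the electrophile. Bu3SnLi (THF, −78 °C) should add to the carbonyl of 18 to give the lithium alkoxide F1. Acylation in the flask with (CF3CO)2O and pyridine should give the trifluoroacetate F2, which ionises with loss of isobutene to the stannylcyclobutenone F3. Stille coupling of F3 with chloride 13 (Pd2(dba)3 as zerovalent palladium source, tri(2-furyl)phosphine, CuI, DMF, rt) should join the less hindered allyl terminus with retention of E geometry and return to the route at 22.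

Step 11. The Brønsted acid may start cyclisation of the diene chain or addition of the quinone hydroxyl to the side-chain alkene (chromene-type ring closure) before the tert-butyl group has gone. Fallback: set out from 26 and exchange the tert-butyl group under aprotic, buffered conditions. Me3SiOSO2CF3 with 2,6-lutidine (CH2Cl2, −78 to 0 °C) should silylate the carbonyl oxygen that is vinylogous to the tert-butoxy group and expel isobutene to the base, giving the ortho-quinone silyl ether F4. Hydrolysis with pH 7 phosphate buffer should give the hydroxyquinone in its para-quinone tautomer, which is 27.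

Step 2. The acid and heat may ionise the allylic orthoester, with elimination to a diene or erosion of enantiopurity, before the rearrangement at the hindered terminus takes place. Fallback: set out from 2 and use an ester-enolate (Ireland–Claisen) rearrangement under basic, low-temperature conditions. Acetylation (Ac2O, Et3N, cat. 4-dimethylaminopyridine) should give the acetate F5. Lithium diisopropylamide and Me3SiCl (THF, −78 °C) should give the silyl ketene acetal F6, which on warming to 60 °C should rearrange suprafacially to the trimethylsilyl ester F7. Aqueous work-up should give the acid F8, and LiAlH4 reduction of F8 returns to the route at 6, bypassing 5.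

**Further compounds**

F1 | step 9 | lithium 2,3-di-tert-butoxy-4-methoxy-4-(1-methoxyethenyl)-1-(tributylstannyl)cyclobut-2-en-1-olate | [Li+].[O-]C1([Sn](CCCC)(CCCC)CCCC)C(OC(C)(C)C)=C(OC(C)(C)C)C1(OC)C(=C)OC
F2 | step 9 | 2,3-di-tert-butoxy-4-methoxy-4-(1-methoxyethenyl)-1-(tributylstannyl)cyclobut-2-en-1-yl trifluoroacetate | FC(F)(F)C(=O)OC1([Sn](CCCC)(CCCC)CCCC)C(OC(C)(C)C)=C(OC(C)(C)C)C1(OC)C(=C)OC
F3 | step 9 | 2-tert-butoxy-4-methoxy-4-(1-methoxyethenyl)-3-(tributylstannyl)cyclobut-2-en-1-one | COC(=C)C1(OC)C([Sn](CCCC)(CCCC)CCCC)=C(OC(C)(C)C)C1=O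
F4 | step 11 | 5-methoxy-3-R-4-(trimethylsilyloxy)cyclohexa-3,5-diene-1,2-dione | COC1=CC(=O)C(=O)C(C/C=C(\C)CC[C@@H]2C(C)=CCCC2(C)C)=C1O[Si](C)(C)C
F5 | step 2 | (1R)-2,4,4-trimethylcyclohex-2-en-1-yl acetate | CC(=O)O[C@@H]1CCC(C)(C)C=C1C
F6 | step 2 | trimethyl({1-[(1R)-2,4,4-trimethylcyclohex-2-en-1-yl]oxyethenyl}oxy)silane | C=C(O[Si](C)(C)C)O[C@@H]1CCC(C)(C)C=C1C
F7 | step 2 | trimethylsilyl 2-[(1S)-2,6,6-trimethylcyclohex-2-en-1-yl]acetate | C[Si](C)(C)OC(=O)C[C@@H]1C(C)=CCCC1(C)C
F8 | step 2 | 2-[(1S)-2,6,6-trimethylcyclohex-2-en-1-yl]acetic acid | OC(=O)C[C@@H]1C(C)=CCCC1(C)C
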